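**Retrosynthetic overview** (side chain numbered C11–C18 outward from the carbinol carbon C9; C13 and C16 carry the peroxide, C18 is the carboxyl carbon)
1. C16–C17, last C–C bond: anti-selective addition of a chiral propanoate titanium enolate to a six-membered peroxycarbenium ion; sets C16 and C17.
2. 1,2-Dioxane, the only ring that is built and built last: a C13 hydroperoxide (from cobalt-mediated radical hydroperoxidation of a C12=C13 alkene) closes onto a C16 acetal.
3. C9–C11, key bond: the C11 terminus of an allylic acetate (an electrophile) is inverted via π-allylpalladium/SmI2 into an allylsamarium nucleophile and added to the C9 ketone; sets C9. With respect to the later C13 oxygen, C11 is a d3 (homoenolate-type) donor.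
4. Rings A and B are not constructed: the trans-decalin (C5, C10, and C8 by equilibration) comes from a commercial labdane-derived lactone cut down by two carbons to the C9 ketone; C11–C16 come from a commercial monoterpene acetate.
5. Ring order: rings A/B (chiral pool), then side-chain coupling, then dioxane ring, then propanoic acid terminus.

Assumption: decalin atoms carry labdane numbers C1–C10, and all three starting materials are taken as catalogue compounds.

**Step 1**
Reactants: 1 (+)-sclareolide [(3aR,5aS,9aS,9bR)-3a,6,6,9a-tetramethyldecahydronaphtho[2,1-b]furan-2(1H)-one]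
Product: 3 9(11)-dehydrosclareolide [(3aR,5aS,9aS)-3a,6,6,9a-tetramethyl-4,5,5a,6,7,8,9,9a-octahydronaphtho[2,1-b]furan-2(3aH)-one; C9=C11 butenolide], via 11α-phenylselanylsclareolide 2 (not isolated)
Conditions: LiN(i-Pr)2, THF, −78 °C; PhSeBr; then 30% H2O2, pyridine, CH2Cl2, 0 °C to rt
Reagents that add atoms: none
Why: α-selenenylation of the lactone enolate from the open α face places selenium cis to the axial H9, so the selenoxide syn-elimination (H9 is the only β-hydrogen) gives the C9=C11 butenolide while C5, C8 and C10 stay untouched.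

**Step 2**
Reactants: 3 9(11)-dehydrosclareolide
Product: 5 (2R,4aS,8aS)-2-hydroxy-2,5,5,8a-tetramethyloctahydronaphthalen-1(2H)-one (8α-hydroxy C9 ketone), via 8α-glyoxyloyloxy ketone 4 (not isolated)
Conditions: O3, CH2Cl2/MeOH, −78 °C; Me2S; then K2CO3 (cat.), MeOH, 0 °C
Reagents that add atoms: ozone, [O-][O+]=O
Why: ozonolysis of the conjugated C9=C11 bond excises C11 and C12 as a glyoxylate ester on the C8 oxygen, which mild methanolysis removes; no stereocentre is touched.

**Step 3**
Reactants: 5 (2R,4aS,8aS)-2-hydroxy-2,5,5,8a-tetramethyloctahydronaphthalen-1(2H)-one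
Product: 6 (2R,4aS,8aS)-2,5,5,8a-tetramethyloctahydronaphthalen-1(2H)-one
Conditions: SmI2 (2.5 equiv), THF/MeOH, −78 °C to rt; then NaOMe, MeOH, rt
Reagents that add atoms: none
Why: SmI2 reduction of an α-hydroxy ketone (ketyl formation, loss of the α-oxygen, protonation) removes the C8 oxygen, and base equilibration sets C8 with its methyl equatorial (8α), because the epimer would hold it syn-axial to the C10 methyl.

**Step 4**
Reactants: 7 geranyl acetate [(2E)-3,7-dimethylocta-2,6-dien-1-yl acetate]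
Product: 9 (2E)-6,6-dimethoxy-3-methylhex-2-en-1-yl acetate, via (2E)-3-methyl-6-oxohex-2-en-1-yl acetate 8 (not isolated)
Conditions: O3 (1.0 equiv), CH2Cl2/MeOH, −78 °C; Me2S; then TsOH (cat.), MeOH, 3 Å MS, rt
Reagents that add atoms: methanol, CO
Why: chemoselective ozonolysis cleaves the electron-rich 6,7-alkene rather than the acetate-deactivated 2,3-alkene, and acid-catalysed acetalisation masks the aldehyde so that it survives step 5 and later serves as the C16 electrophile.

**Step 5 (key step)**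
Reactants: 6 (2R,4aS,8aS)-2,5,5,8a-tetramethyloctahydronaphthalen-1(2H)-one; 9 (2E)-6,6-dimethoxy-3-methylhex-2-en-1-yl acetate
Product: 11 (1R,2R,4aS,8aS)-1-[(2E)-6,6-dimethoxy-3-methylhex-2-en-1-yl]-2,5,5,8a-tetramethyldecahydronaphthalen-1-ol (E/Z mixture at C12=C13 acceptable), via [(2E)-6,6-dimethoxy-3-methylhex-2-en-1-yl]samarium diiodide 10 (not isolated)
Conditions: Pd(PPh3)4 (5 mol%), SmI2 (2.5 equiv), THF, rt
Reagents that add atoms: none
Why: in this palladium-catalysed reductive (Barbier-type) allylation, zerovalent palladium turns the allylic acetate into an electrophilic π-allylpalladium complex that SmI2 reduces to a nucleophilic allylsamarium (polarity inversion at C11, a homoenolate-type donor toward the future C13 oxygen), which adds to the hindered C9 ketone through its unsubstituted terminus and, like other bulky carbon nucleophiles on 2,2,6-trisubstituted cyclohexanones, along the equatorial trajectory on the β face, giving the equatorial side chain and axial 9α-hydroxyl (C9 = R); scrambling of the alkene geometry does not matter because that alkene is consumed in step 6.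

**Step 6**
Reactants: 11 (1R,2R,4aS,8aS)-1-[(2E)-6,6-dimethoxy-3-methylhex-2-en-1-yl]-2,5,5,8a-tetramethyldecahydronaphthalen-1-ol
Product: 12 (1R,2R,4aS,8aS)-1-{6,6-dimethoxy-3-methyl-3-[(triethylsilyl)peroxy]hexyl}-2,5,5,8a-tetramethyldecahydronaphthalen-1-ol (about 1:1 at C13)
Conditions: Co(thd)2 (10 mol%; thd = 2,2,6,6-tetramethylheptane-3,5-dionate), O2 (1 atm), Et3SiH (3 equiv), ClCH2CH2Cl, rt
Reagents that add atoms: dioxygen, O=O; triethylsilane, CC[SiH](CC)CC
Why: Isayama–Mukaiyama hydroperoxysilylation: hydrogen-atom transfer from a cobalt hydride to C12 gives the tertiary C13 radical (the same from the E and the Z alkene), which traps O2 and is silylated; the radical is planar and remote from all stereocentres, so C13 forms without facial control and the 13S series is selected by the separation in step 8.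

**Step 7**
Reactants: 12 (1R,2R,4aS,8aS)-1-{6,6-dimethoxy-3-methyl-3-[(triethylsilyl)peroxy]hexyl}-2,5,5,8a-tetramethyldecahydronaphthalen-1-ol
Product: 14 (1R,2R,4aS,8aS)-1-[2-(6-methoxy-3-methyl-1,2-dioxan-3-yl)ethyl]-2,5,5,8a-tetramethyldecahydronaphthalen-1-ol (C13 epimers, both anomers at C16), via C13 hydroperoxide 13 (not isolated)
Conditions: HF·pyridine, THF, 0 °C; then PPTS (10 mol%), CH2Cl2, 4 Å MS, rt
Reagents that add atoms: none
Why: O–Si cleavage frees the tertiary hydroperoxide, which closes onto the dimethyl acetal by acid-catalysed intramolecular transacetalisation (6-exo) to the 3-methoxy-1,2-dioxane; the C16 configuration is irrelevant because C16 becomes planar in step 8, and the hindered tertiary C9 hydroxyl does not compete.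

**Step 8**
Reactants: 14 (1R,2R,4aS,8aS)-1-[2-(6-methoxy-3-methyl-1,2-dioxan-3-yl)ethyl]-2,5,5,8a-tetramethyldecahydronaphthalen-1-ol; 15 (4R)-4-benzyl-3-propanoyl-1,3-thiazolidine-2-thione
Product: 17 (2S)-1-[(4R)-4-benzyl-2-thioxo-1,3-thiazolidin-3-yl]-2-[(3S,6S)-6-{2-[(1R,2R,4aS,8aS)-1-hydroxy-2,5,5,8a-tetramethyldecahydronaphthalen-1-yl]ethyl}-6-methyl-1,2-dioxan-3-yl]propan-1-one, via chlorotitanium (Z)-enolate 16 (not isolated)
Conditions: 15 (1.5 equiv), TiCl4 (1.6 equiv), i-Pr2NEt (1.7 equiv), CH2Cl2, −78 to −40 °C; then 14, SnCl4 (1.1 equiv, Lewis-acid promoter), −78 °C; SiO2 separation of the C13 epimers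
Reagents that add atoms: none
Why: Proposed new method: the Lewis acid ionises the peroxyacetal to a six-membered peroxycarbenium ion (as in the known additions of silyl ketene acetals to 3-alkoxy-1,2-dioxanes), and the chelated chlorotitanium (Z)-enolate of the N-propanoyl thiazolidinethione (closest known reaction: its anti-selective addition to dialkyl acetals) attacks C16 through an open transition state on the enolate face away from the benzyl group, which sets C17 (S) and, through the anti topicity, C16 (S) in both C13 epimers; the 13S adduct (methyl cis to the propanoyl-bearing carbon) is then separated from its 13R epimer.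

**Step 9**
Reactants: 17 (2S)-1-[(4R)-4-benzyl-2-thioxo-1,3-thiazolidin-3-yl]-2-[(3S,6S)-6-{2-[(1R,2R,4aS,8aS)-1-hydroxy-2,5,5,8a-tetramethyldecahydronaphthalen-1-yl]ethyl}-6-methyl-1,2-dioxan-3-yl]propan-1-one
Product: 18 (2S)-2-[(3S,6S)-6-{2-[(1R,2R,4aS,8aS)-1-hydroxy-2,5,5,8a-tetramethyldecahydronaphthalen-1-yl]ethyl}-6-methyl-1,2-dioxan-3-yl]propanoic acid (CNP0328037.1)
Conditions: LiOH, THF/H2O (3:1), 0 °C; then aq. HCl to pH 3
Reagents that add atoms: lithium hydroxide, [Li+].[OH-]
Why: acyl substitution by hydroxide at the activated exocyclic carbonyl of the N-acyl thiazolidinethione runs at 0 °C, too mild for enolisation or retro-oxa-Michael opening, so C16 and C17 are kept and the dialkyl peroxide and tertiary alcohol survive.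

**Compound list**
1 | (+)-sclareolide | O=C1C[C@H]2[C@@](C)(CC[C@H]3C(C)(C)CCC[C@]23C)O1 | starting material
2 | 11α-phenylselanylsclareolide | O=C1[C@@H]([Se]c2ccccc2)[C@H]3[C@@](C)(CC[C@H]4C(C)(C)CCC[C@]34C)O1 | intermediate
3 | 9(11)-dehydrosclareolide (C9=C11 butenolide) | O=C1C=C2[C@@](C)(CC[C@H]3C(C)(C)CCC[C@]23C)O1 | intermediate
4 | (2R,4aS,8aS)-2,5,5,8a-tetramethyl-1-oxodecahydronaphthalen-2-yl oxoacetate (8α-glyoxyloyloxy ketone) | O=C1[C@](C)(OC(=O)C=O)CC[C@H]2C(C)(C)CCC[C@]12C | intermediate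
5 | (2R,4aS,8aS)-2-hydroxy-2,5,5,8a-tetramethyloctahydronaphthalen-1(2H)-one | O=C1[C@](C)(O)CC[C@H]2C(C)(C)CCC[C@]12C | intermediate
6 | (2R,4aS,8aS)-2,5,5,8a-tetramethyloctahydronaphthalen-1(2H)-one | O=C1[C@H](C)CC[C@H]2C(C)(C)CCC[C@]12C | intermediate
7 | geranyl acetate | CC(=O)OC/C=C(\C)CCC=C(C)C | starting material
8 | (2E)-3-methyl-6-oxohex-2-en-1-yl acetate | CC(=O)OC/C=C(\C)CCC=O | intermediate
9 | (2E)-6,6-dimethoxy-3-methylhex-2-en-1-yl acetate | CC(=O)OC/C=C(\C)CCC(OC)OC | intermediate
10 | [(2E)-6,6-dimethoxy-3-methylhex-2-en-1-yl]samarium diiodide | COC(OC)CC/C(C)=C/C[Sm](I)I | intermediate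
11 | (1R,2R,4aS,8aS)-1-[(2E)-6,6-dimethoxy-3-methylhex-2-en-1-yl]-2,5,5,8a-tetramethyldecahydronaphthalen-1-ol | COC(OC)CC/C(C)=C/C[C@@]1(O)[C@H](C)CC[C@H]2C(C)(C)CCC[C@@]21C | intermediate
12 | (1R,2R,4aS,8aS)-1-{6,6-dimethoxy-3-methyl-3-[(triethylsilyl)peroxy]hexyl}-2,5,5,8a-tetramethyldecahydronaphthalen-1-ol (13RS) | CC[Si](CC)(CC)OOC(C)(CC[C@@]1(O)[C@H](C)CC[C@H]2C(C)(C)CCC[C@@]21C)CCC(OC)OC | intermediate
13 | (1R,2R,4aS,8aS)-1-(3-hydroperoxy-6,6-dimethoxy-3-methylhexyl)-2,5,5,8a-tetramethyldecahydronaphthalen-1-ol (13RS) | OOC(C)(CC[C@@]1(O)[C@H](C)CC[C@H]2C(C)(C)CCC[C@@]21C)CCC(OC)OC | intermediate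
14 | (1R,2R,4aS,8aS)-1-[2-(6-methoxy-3-methyl-1,2-dioxan-3-yl)ethyl]-2,5,5,8a-tetramethyldecahydronaphthalen-1-ol (13RS, 16RS) | COC1CCC(C)(CC[C@@]2(O)[C@H](C)CC[C@H]3C(C)(C)CCC[C@@]32C)OO1 | intermediate
15 | (4R)-4-benzyl-3-propanoyl-1,3-thiazolidine-2-thione | CCC(=O)N1[C@H](Cc2ccccc2)CSC1=S | starting material
16 | trichlorotitanium (Z)-1-[(4R)-4-benzyl-2-thioxo-1,3-thiazolidin-3-yl]prop-1-en-1-olate | C/C=C(\O[Ti](Cl)(Cl)Cl)N1[C@H](Cc2ccccc2)CSC1=S | intermediate
17 | (2S)-1-[(4R)-4-benzyl-2-thioxo-1,3-thiazolidin-3-yl]-2-[(3S,6S)-6-{2-[(1R,2R,4aS,8aS)-1-hydroxy-2,5,5,8a-tetramethyldecahydronaphthalen-1-yl]ethyl}-6-methyl-1,2-dioxan-3-yl]propan-1-one | C[C@H](C(=O)N1[C@H](Cc2ccccc2)CSC1=S)[C@@H]3CC[C@@](C)(CC[C@@]4(O)[C@H](C)CC[C@H]5C(C)(C)CCC[C@@]54C)OO3 | intermediate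
18 | (2S)-2-[(3S,6S)-6-{2-[(1R,2R,4aS,8aS)-1-hydroxy-2,5,5,8a-tetramethyldecahydronaphthalen-1-yl]ethyl}-6-methyl-1,2-dioxan-3-yl]propanoic acid | C[C@H](C(=O)O)[C@@H]1CC[C@@](C)(CC[C@@]2(O)[C@H](C)CC[C@H]3C(C)(C)CCC[C@@]32C)OO1 | target

**Totals and risks**
Total step count: 9. Longest linear sequence: 8 steps (1 → 3 → 5 → 6 → 11 → 12 → 14 → 17 → 18; step 4 is the side branch). Known limitation besides the three risks below: step 6 gives both C13 epimers, so at most half of the material reaches 17.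

Risk 1, step 5 (allylsamarium addition to a ketone flanked by a quaternary and a tertiary carbon; possible allyl dimerisation, enolisation or attack on the other face).

Risk 2, step 8 (untested pairing of a peroxycarbenium ion with a chiral titanium enolate; Lewis acid in the presence of the free tertiary alcohol and the O–O bond). Fallback, setting out from 14 and returning at 18: mild aqueous acid (0.5 M HCl, THF) hydrolyses 14 to the peroxyhemiacetal 6-{2-[(1R,2R,4aS,8aS)-1-hydroxy-2,5,5,8a-tetramethyldecahydronaphthalen-1-yl]ethyl}-6-methyl-1,2-dioxan-3-ol F1. Wittig olefination of its open hydroperoxy-aldehyde form with methyl 2-(triphenylphosphoranylidene)propanoate, then Et2NH in CF3CH2OH, closes the ring by intramolecular oxa-Michael addition. This gives, after chromatographic separation of the diastereomers (substrate control only at C16 and C17), methyl (2S)-2-[(3S,6S)-6-{2-[(1R,2R,4aS,8aS)-1-hydroxy-2,5,5,8a-tetramethyldecahydronaphthalen-1-yl]ethyl}-6-methyl-1,2-dioxan-3-yl]propanoate F2. LiOH (THF/H2O, 0 °C) then gives 18.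

Risk 3, step 2 (slow ozonolysis of a hindered, electron-poor butenolide; possible α-ketol rearrangement of 5 under base). Fallback, setting out from 1 and returning at 6: i-Bu2AlH (CH2Cl2, −78 °C) reduces 1 to sclareolide lactol F3. Alkoxy-radical fragmentation (PhI(OAc)2, I2, hν) gives 11-iododriman-8α-yl formate F4. Dehydroiodination (AgF, pyridine) gives drim-9(11)-en-8α-yl formate F5. Ozonolysis (O3; Me2S) gives 9-oxo-11-nordriman-8α-yl formate F6. SmI2 (THF/MeOH) followed by NaOMe then cleaves the α-acyloxy group and equilibrates C8 to give 6.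

**Further compounds**
F1 | step 8 | 6-{2-[(1R,2R,4aS,8aS)-1-hydroxy-2,5,5,8a-tetramethyldecahydronaphthalen-1-yl]ethyl}-6-methyl-1,2-dioxan-3-ol | OC1CCC(C)(CC[C@@]2(O)[C@H](C)CC[C@H]3C(C)(C)CCC[C@@]32C)OO1
F2 | step 8 | methyl (2S)-2-[(3S,6S)-6-{2-[(1R,2R,4aS,8aS)-1-hydroxy-2,5,5,8a-tetramethyldecahydronaphthalen-1-yl]ethyl}-6-methyl-1,2-dioxan-3-yl]propanoate | C[C@H](C(=O)OC)[C@@H]1CC[C@@](C)(CC[C@@]2(O)[C@H](C)CC[C@H]3C(C)(C)CCC[C@@]32C)OO1
F3 | step 2 | sclareolide lactol | OC1C[C@H]2[C@@](C)(CC[C@H]3C(C)(C)CCC[C@]23C)O1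
F4 | step 2 | 11-iododriman-8α-yl formate | IC[C@H]1[C@](C)(OC=O)CC[C@H]2C(C)(C)CCC[C@]12C
F5 | step 2 | drim-9(11)-en-8α-yl formate | C=C1[C@](C)(OC=O)CC[C@H]2C(C)(C)CCC[C@]12C
F6 | step 2 | 9-oxo-11-nordriman-8α-yl formate | O=C1[C@](C)(OC=O)CC[C@H]2C(C)(C)CCC[C@]12C
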